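**Plan**
- Ring C is cut at O1–C2 (cyclodehydration) and C2–C3 (aroyl transfer); this leaves an ortho-hydroxyaryl methoxymethyl ketone, which already holds C3 and C4, and 4-methoxybenzoyl chloride as ring B.
- Ring A is cut at C4a–C8a (6π closure) and C5–C6 (vinyllithium addition), then the side chain at C4–C4a (acetylide acylation).
- Enabling feature: in ring A, C6, C7, C8 and C8a carry four contiguous oxygens, C5 carries hydrogen and C4a carbon. That is the four carbons of dimethyl squarate plus a two-carbon E-alkene bearing the masked C4 ketone.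
- Forward: the C3–C4–C4a–C5 chain is assembled, ketalised and turned into an E-vinyl iodide, joined to the squarate, ring A is formed by thermal ring expansion, and ring C is closed last.
- The target has no stereocentre. The only geometric element, the E-alkene, comes from syn hydrozirconation followed by retentive iodination.

Key step: step 7

Remark: the stereocentres that appear in 6, 14, 15, 17 and 22 are racemic, are written without descriptor, and all are erased before the achiral target.

**Step 1**
Reactants: 1 methoxyacetyl chloride; 2 N,O-dimethylhydroxylamine hydrochloride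
Product: 3 N,2-dimethoxy-N-methylacetamide
Conditions: pyridine (2.2 equiv), CH2Cl2, 0 °C → rt
Reagents that add atoms: none
Why: N-acylation gives the Weinreb amide, chosen because direct Lewis-acid acylation of a silylalkyne with an α-alkoxy acid chloride would lose CO to a methoxymethyl cation.

**Step 2**
Reactants: 3 N,2-dimethoxy-N-methylacetamide; 4 ethynyltrimethylsilane
Product: 7 1-methoxy-4-(trimethylsilyl)but-3-yn-2-one, via lithium (trimethylsilyl)acetylide 5 (not isolated), via lithium hemiaminal adduct 6 (not isolated)
Conditions: 4, n-BuLi, THF, −78 °C; then 3, −78 → 0 °C; cold 1 M HCl quench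
Reagents that add atoms: none
Why: Weinreb ketone synthesis, in which the chelated tetrahedral adduct survives until the quench so that no second addition occurs, and the acidic quench protonates the released amine before it can add to the ynone.

**Step 3**
Reactants: 7 1-methoxy-4-(trimethylsilyl)but-3-yn-2-one
Product: 8 2-(methoxymethyl)-2-[(trimethylsilyl)ethynyl]-1,3-dioxolane
Conditions: Me3SiOCH2CH2OSiMe3, Me3SiOTf (cat.), CH2Cl2, −78 → 0 °C; pyridine quench
Reagents that add atoms: 1,2-bis(trimethylsilyloxy)ethane, C[Si](C)(C)OCCO[Si](C)(C)C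
Why: Silyl-triflate-catalysed ketalisation with the bis-silyl ether of ethylene glycol is aprotic and cold, so conjugate addition to the ynone is avoided, and it is driven by formation of hexamethyldisiloxane.

**Step 4**
Reactants: 8 2-(methoxymethyl)-2-[(trimethylsilyl)ethynyl]-1,3-dioxolane
Product: 9 2-ethynyl-2-(methoxymethyl)-1,3-dioxolane
Conditions: K2CO3 (0.2 equiv), MeOH, rt; careful concentration (volatile)
Reagents that add atoms: none
Why: Methoxide-catalysed protodesilylation of the alkynylsilane, to which the ketal and the ether are inert.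

**Step 5**
Reactants: 9 2-ethynyl-2-(methoxymethyl)-1,3-dioxolane
Product: 11 (E)-2-(2-iodoethenyl)-2-(methoxymethyl)-1,3-dioxolane, via alkenylzirconocene chloride 10 (not isolated)
Conditions: Cp2Zr(H)Cl, THF, rt, dark; then iodine, 0 °C; aq. Na2S2O3
Reagents that add atoms: iodine, [I][I]
Why: Hydrozirconation–iodination, in which syn addition places zirconium on the unhindered terminal carbon and iododezirconation retains configuration, so only the E-iodide should form.

**Step 6**
Reactants: 11 (E)-2-(2-iodoethenyl)-2-(methoxymethyl)-1,3-dioxolane; 12 dimethyl squarate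
Product: 15 4-[(E)-2-(2-(methoxymethyl)-1,3-dioxolan-2-yl)ethenyl]-2,3,4-trimethoxycyclobut-2-en-1-one (racemic), via vinyllithium 13 (not isolated), via lithium alkoxide 14 (not isolated)
Conditions: t-BuLi (2 equiv), Et2O, −78 °C; cannulate into 12, THF, −78 °C; MeOTf, −78 → 0 °C; aq. NaHCO3; keep cold and use promptly
Reagents that add atoms: methyl trifluoromethanesulfonate, COS(=O)(=O)C(F)(F)F
Why: Iodine–lithium exchange retains the E geometry, the vinyllithium adds 1,2 to one of the two equivalent squarate carbonyls, and the tertiary lithium alkoxide is capped in the same pot by the hard methylating agent (organolithium addition to a squarate ester with O-alkylation); the new quaternary carbon forms racemic and is flattened in step 7.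

**Step 7**
Reactants: 15 4-[(E)-2-(2-(methoxymethyl)-1,3-dioxolan-2-yl)ethenyl]-2,3,4-trimethoxycyclobut-2-en-1-one
Product: 18 6-[2-(methoxymethyl)-1,3-dioxolan-2-yl]-2,3,4-trimethoxyphenol, via dienylketene 16 (not isolated), via cyclohexadienone 17 (not isolated)
Conditions: degassed toluene (0.02 M), 110 °C, Ar
Reagents that add atoms: none
Why: Heating opens the cyclobutenone by thermal 4π conrotatory cleavage of its C1–C4 bond to dienylketene 16. A 6π disrotatory electrocyclisation then joins the ketene carbon (future C8a) to the alkene terminus (future C4a), closing ring A as a six-membered carbocycle, and enolisation of dienone 17 gives the aromatic phenol, which makes the sequence irreversible. The closest known reaction type is the Moore rearrangement of squarate-derived 4-alkenyl-4-alkoxycyclobutenones to mono-protected hydroquinones. No lasting stereocentre is formed, since the racemic quaternary carbon of 15 and the sp3 carbon of 17 both become aromatic carbons. The step needs torquoselectivity, which the donor 4-methoxy group secures by rotating outward so that the alkenyl group turns inward, cis to the ketene; the E-alkene puts hydrogen on the inside of the closing terminus and keeps the ketal oxygens away from the ketene. The substitution pattern (hydroxyl on C8a next to the side chain, methoxy groups on C6, C7 and C8, hydrogen on C5) follows from connectivity alone.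

**Step 8**
Reactants: 18 6-[2-(methoxymethyl)-1,3-dioxolan-2-yl]-2,3,4-trimethoxyphenol
Product: 19 1-(2-hydroxy-3,4,5-trimethoxyphenyl)-2-methoxyethan-1-one
Conditions: 2 M aq. HCl, THF, 50 °C
Reagents that add atoms: water, O
Why: Acid-catalysed ketal hydrolysis through an aryl-stabilised oxocarbenium ion releases the ketone, which is held by a hydrogen bond to the ortho hydroxyl, while the methyl ethers are inert to dilute acid.

**Step 9**
Reactants: 19 1-(2-hydroxy-3,4,5-trimethoxyphenyl)-2-methoxyethan-1-one; 20 4-methoxybenzoyl chloride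
Product: 21 6-(2-methoxyacetyl)-2,3,4-trimethoxyphenyl 4-methoxybenzoate
Conditions: pyridine, DMAP (cat.), 0 °C → rt
Reagents that add atoms: none
Why: O-acylation under nucleophilic catalysis (N-acylpyridinium ion) overcomes the hydrogen-bonded, flanked phenol and gives the aryl ester needed for acyl migration.

**Step 10**
Reactants: 21 6-(2-methoxyacetyl)-2,3,4-trimethoxyphenyl 4-methoxybenzoate
Product: 22 1-(2-hydroxy-3,4,5-trimethoxyphenyl)-2-methoxy-3-(4-methoxyphenyl)propane-1,3-dione (racemic)
Conditions: KOt-Bu (2.2 equiv), THF, 0 °C → rt; then 1 M HCl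
Reagents that add atoms: none
Why: Baker–Venkataraman rearrangement, in which the ketone enolate attacks the neighbouring ester carbonyl through a six-membered transition state and the cyclic hemiketal alkoxide collapses to the phenoxide of the 1,3-diketone, whose enolate is the thermodynamic sink; the CH(OMe) centre is racemic and is lost in step 11.

**Step 11**
Reactants: 22 1-(2-hydroxy-3,4,5-trimethoxyphenyl)-2-methoxy-3-(4-methoxyphenyl)propane-1,3-dione
Product: 23 auranetin
Conditions: H2SO4 (cat.), AcOH, 100 °C
Reagents that add atoms: none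
Why: Acid-catalysed cyclodehydration (flavone synthesis from an ortho-hydroxyaryl 1,3-diketone), in which the phenol adds to the aroyl carbonyl and loss of water gives the aromatic 4-pyranone, closing ring C with the C3 methoxy group already in place.

**Compound list**
1 | methoxyacetyl chloride | COCC(=O)Cl | starting material
2 | N,O-dimethylhydroxylamine hydrochloride | CNOC.Cl | starting material
3 | N,2-dimethoxy-N-methylacetamide | COCC(=O)N(C)OC | intermediate
4 | ethynyltrimethylsilane | C#C[Si](C)(C)C | starting material
5 | lithium (trimethylsilyl)acetylide (not isolated) | [Li]C#C[Si](C)(C)C | intermediate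
6 | lithium 1-methoxy-2-[methoxy(methyl)amino]-4-(trimethylsilyl)but-3-yn-2-olate (racemic, not isolated) | COCC(O[Li])(C#C[Si](C)(C)C)N(C)OC | intermediate
7 | 1-methoxy-4-(trimethylsilyl)but-3-yn-2-one | COCC(=O)C#C[Si](C)(C)C | intermediate
8 | 2-(methoxymethyl)-2-[(trimethylsilyl)ethynyl]-1,3-dioxolane | COCC1(C#C[Si](C)(C)C)OCCO1 | intermediate
9 | 2-ethynyl-2-(methoxymethyl)-1,3-dioxolane | COCC1(C#C)OCCO1 | intermediate
10 | chlorobis(cyclopentadienyl)[(E)-2-(2-(methoxymethyl)-1,3-dioxolan-2-yl)ethenyl]zirconium (not isolated) | COCC1(/C=C/[Zr](Cl)(C2C=CC=C2)C2C=CC=C2)OCCO1 | intermediate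
11 | (E)-2-(2-iodoethenyl)-2-(methoxymethyl)-1,3-dioxolane | COCC1(/C=C/I)OCCO1 | intermediate
12 | dimethyl squarate (3,4-dimethoxycyclobut-3-ene-1,2-dione) | COC1=C(OC)C(=O)C1=O | starting material
13 | [(E)-2-(2-(methoxymethyl)-1,3-dioxolan-2-yl)ethenyl]lithium (not isolated) | COCC1(/C=C/[Li])OCCO1 | intermediate
14 | lithium 1-[(E)-2-(2-(methoxymethyl)-1,3-dioxolan-2-yl)ethenyl]-2,3-dimethoxy-4-oxocyclobut-2-en-1-olate (racemic, not isolated) | COCC1(/C=C/C2(O[Li])C(OC)=C(OC)C2=O)OCCO1 | intermediate
15 | 4-[(E)-2-(2-(methoxymethyl)-1,3-dioxolan-2-yl)ethenyl]-2,3,4-trimethoxycyclobut-2-en-1-one (racemic) | COCC1(/C=C/C2(OC)C(OC)=C(OC)C2=O)OCCO1 | intermediate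
16 | (3Z,5E)-2,3,4-trimethoxy-6-[2-(methoxymethyl)-1,3-dioxolan-2-yl]hexa-1,3,5-trien-1-one (not isolated) | O=C=C(OC)/C(OC)=C(OC)\C=C\C1(COC)OCCO1 | intermediate
17 | 2,3,4-trimethoxy-6-[2-(methoxymethyl)-1,3-dioxolan-2-yl]cyclohexa-2,4-dien-1-one (racemic, not isolated) | COCC1(C2C=C(OC)C(OC)=C(OC)C2=O)OCCO1 | intermediate
18 | 6-[2-(methoxymethyl)-1,3-dioxolan-2-yl]-2,3,4-trimethoxyphenol | COCC1(c2cc(OC)c(OC)c(OC)c2O)OCCO1 | intermediate
19 | 1-(2-hydroxy-3,4,5-trimethoxyphenyl)-2-methoxyethan-1-one | COCC(=O)c1cc(OC)c(OC)c(OC)c1O | intermediate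
20 | 4-methoxybenzoyl chloride | COc1ccc(C(=O)Cl)cc1 | starting material
21 | 6-(2-methoxyacetyl)-2,3,4-trimethoxyphenyl 4-methoxybenzoate | COCC(=O)c1cc(OC)c(OC)c(OC)c1OC(=O)c1ccc(OC)cc1 | intermediate
22 | 1-(2-hydroxy-3,4,5-trimethoxyphenyl)-2-methoxy-3-(4-methoxyphenyl)propane-1,3-dione (racemic) | COC(C(=O)c1ccc(OC)cc1)C(=O)c1cc(OC)c(OC)c(OC)c1O | intermediate
23 | auranetin, 3,6,7,8-tetramethoxy-2-(4-methoxyphenyl)-4H-chromen-4-one | COc1ccc(-c2oc3c(OC)c(OC)c(OC)cc3c(=O)c2OC)cc1 | target

**Totals**
Total step count: 11. Longest linear sequence: 11 steps, from methoxyacetyl chloride 1 to auranetin 23.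

**Steps most likely to fail**

Step 6. The halogen–lithium exchange leaves tert-butyl iodide and possibly surplus t-BuLi in the pot. Alkylation or protonation of the vinyllithium, or attack of the alkyllithium on the squarate, may then erode the 1,2-addition. The fallback makes the nucleophile by tin–lithium exchange and sets out from alkyne 9. Hydrostannylation (Bu3SnH, PdCl2(PPh3)2 cat., THF, 0 °C), steered to the terminal carbon by the quaternary propargylic centre, should give tributyl[(E)-2-(2-(methoxymethyl)-1,3-dioxolan-2-yl)ethenyl]stannane F1. Treatment with n-BuLi (1 equiv, THF, −78 °C) exchanges tin for lithium, leaving only inert tetraalkyltin, and the route is rejoined at vinyllithium 13.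

Step 7. The ketene opened from the methyl ether may be lost before it cyclises, through incomplete torquoselectivity, dimerisation or capture by adventitious nucleophiles. The fallback runs the same ring expansion on the free carbinol, the best-documented substrate class for it, and introduces the C6 methyl group afterwards. It sets out from lithium alkoxide 14.
- An NH4Cl quench in place of MeOTf should give 4-hydroxy-4-[(E)-2-(2-(methoxymethyl)-1,3-dioxolan-2-yl)ethenyl]-2,3-dimethoxycyclobut-2-en-1-one F2.
- Heating in degassed toluene under argon should lead through the hydroxy dienylketene (3Z,5E)-4-hydroxy-2,3-dimethoxy-6-[2-(methoxymethyl)-1,3-dioxolan-2-yl]hexa-1,3,5-trien-1-one F3 and 4-hydroxy-2,3-dimethoxy-6-[2-(methoxymethyl)-1,3-dioxolan-2-yl]cyclohexa-2,4-dien-1-one F4 to the hydroquinone 2,3-dimethoxy-5-[2-(methoxymethyl)-1,3-dioxolan-2-yl]benzene-1,4-diol F5.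
- Aqueous HCl in THF should unmask 1-(2,5-dihydroxy-3,4-dimethoxyphenyl)-2-methoxyethan-1-one F6.
- MeI (1 equiv), K2CO3, acetone under argon should methylate only the 5-hydroxyl, because the 2-hydroxyl is chelated to the ketone, and the route is rejoined at ketone 19.

Step 10. Base-mediated cleavage of the crowded aryl ester (de-aroylation back to 19) or retro-Claisen fragmentation of the diketone may outrun the intramolecular acyl shift. The fallback is an Allan–Robinson condensation that sets out from ketone 19. Fusion with 4-methoxybenzoic anhydride and sodium 4-methoxybenzoate at 170–180 °C, followed by brief aqueous-ethanolic KOH to cleave residual esters, should build ring C in one operation and arrive directly at auranetin 23. It passes in the melt through 21 and 22 and adds no compound outside the list (none F0).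

**Further compounds**
F1 | step 6 | tributyl[(E)-2-(2-(methoxymethyl)-1,3-dioxolan-2-yl)ethenyl]stannane | CCCC[Sn](CCCC)(CCCC)/C=C/C1(COC)OCCO1
F2 | step 7 | 4-hydroxy-4-[(E)-2-(2-(methoxymethyl)-1,3-dioxolan-2-yl)ethenyl]-2,3-dimethoxycyclobut-2-en-1-one (racemic) | COCC1(/C=C/C2(O)C(OC)=C(OC)C2=O)OCCO1
F3 | step 7 | (3Z,5E)-4-hydroxy-2,3-dimethoxy-6-[2-(methoxymethyl)-1,3-dioxolan-2-yl]hexa-1,3,5-trien-1-one | O=C=C(OC)/C(OC)=C(O)\C=C\C1(COC)OCCO1
F4 | step 7 | 4-hydroxy-2,3-dimethoxy-6-[2-(methoxymethyl)-1,3-dioxolan-2-yl]cyclohexa-2,4-dien-1-one (racemic) | COCC1(C2C=C(O)C(OC)=C(OC)C2=O)OCCO1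
F5 | step 7 | 2,3-dimethoxy-5-[2-(methoxymethyl)-1,3-dioxolan-2-yl]benzene-1,4-diol | COCC1(c2cc(O)c(OC)c(OC)c2O)OCCO1
F6 | step 7 | 1-(2,5-dihydroxy-3,4-dimethoxyphenyl)-2-methoxyethan-1-one | COCC(=O)c1cc(O)c(OC)c(OC)c1O
F0 | step 10 | none | none
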